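Assumption: the target has no stereocentre. The transient bis-epoxide 14 should form as a mixture of stereoisomers whose four centres are erased in the same flask, so it is drawn without configuration.

## Analysis of the target

The target is a biflavonol: two 3-hydroxy-2-arylchromen-4-one units, each made of a benzopyranone (rings A and C) and a phenyl ring B, six rings in all. The halves are joined only by one diaryl ether oxygen between C4' of ring B1 and C4''' of ring B2. Unit 1 has 5-OH and 7-OMe on ring A1 and a free 3'-OH on ring B1, ortho to the bridging oxygen; unit 2 has 5-OH and 7-OH on ring A2 and a 3'''-OMe on ring B2, again ortho to the bridge. There is no stereocentre, so every problem is constitutional: ten oxygen substituents must be placed and told apart. The sensitive groups are the two 3-hydroxy-4-pyranones (easily oxidised in base and air, strong metal chelators), six free phenols, the electrophilic C2 of each chromone toward hot hydroxide, and two methyl ethers that must survive the final deprotection. The difficulty is that the halves are almost, but not quite, identical, so they have to be grown one after the other from a diaryl ether with distinguishable ends; in addition, the classical alkaline peroxide route to 3-hydroxyflavones is unreliable for 5-oxygenated systems, which tend to divert to aurones. The strategy rests on the C2=C3 bonds of rings C1 and C2: they are enol-ether double bonds of vinylogous esters and the only non-aromatic alkenes in a biflavone, so both C3–O bonds can be made last by electrophilic oxygen transfer.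

## Retrosynthetic reasoning

**16 from 15.** The four O–benzyl bonds on O5, O3', O5'' and O7'' are cut. Benzyl is chosen because hydrogenolysis is neutral and leaves the two methyl ethers, the diaryl ether and both flavonol units alone, and because one operation frees all four phenols. The forward step has only to avoid saturating the C2=C3 bonds.

**15 from 13 through 14.** The two C3–O bonds are cut, one in each unit, which leads back to biflavone 13 with two unsubstituted C3 positions. This is the place to cut because 13 is reachable by the most reliable flavone chemistry, whereas carrying a C3 oxygen through ring construction would force a different and less dependable ring synthesis on each half. The forward reaction has to transfer one oxygen atom to each C2=C3 bond, giving bis-epoxide 14, and then isomerise both oxiranes to enols. It must not touch the alkoxyarenes or the benzylic positions. O5 is kept as a benzyl ether in 13 so that no free phenol is exposed to the oxidant and no hydrogen bond to C4=O lowers the electron density of the double bond.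

**13 from 12.** The O1–C2 bond of unit 1 is cut and two hydrogens are returned, giving 2'-hydroxychalcone 12. Oxidative cyclisation of a chalcone is neutral to the flavone of unit 2 that is already present, and it needs no oxygen at C3.

**12 from 11 and 2.** The Cα=Cβ bond of the chalcone (the later C3–C2 bond of unit 1) is cut to aldehyde 11 and acetophenone 2. Ring A1 thus enters complete, with O7 as the methyl ether and O5 already differentiated as a benzyl ether. The forward aldol condensation has only one enolisable partner.

**11 from 10.** The O1–C2 bond of unit 2 is cut to the 1,3-diketone 10, which still carries the aldehyde of ring B1 as its dimethyl acetal. One acid treatment closes the pyranone and unmasks the aldehyde, so no separate deprotection is needed.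

**10 from 9 and 4.** The bond between the future C3 and C2 of unit 2 is cut to methyl ester 9 and acetophenone 4 (crossed Claisen condensation). The two halves are built by different reactions on purpose. The diaryl ether has an ester at one end and an aldehyde at the other, and the ester end can be addressed by enolate acylation only while the aldehyde is masked.

**9 from 8.** The acetal is removed to aldehyde ester 8. The acetal is needed because the enolate of 4 would add to a free aldehyde faster than to the ester.

**8 from 6 and 7.** The diaryl ether is cut at the C4'–O bond on the side of ring B1, which gives fluoroaldehyde 6 and phenol 7. The cut is placed here because the leaving group then sits para to the formyl group that activates nucleophilic aromatic substitution. The nucleophile 7 has a single free hydroxyl and already carries the methoxy group of ring B2. A nucleophile with two free catechol oxygens would instead pose a choice between them and invite aryl migration from one oxygen to its neighbour. The step also delivers the ester and aldehyde ends in one operation.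

**6 from 5, 2 from 1, 4 from 3.** Each is an O–benzyl disconnection. In 1 and 3 one hydroxyl ortho to the acetyl group stays free because it is held in a hydrogen bond to the carbonyl. That hydroxyl later becomes O1 of the pyranone.

## Alternatives that were turned down

Alternative 1: Ring A1 is dismantled at C4a–C5, C5–C6, C7–C8 and C8–C8a, leading back to a monocyclic 4-pyranone with a diazoacetyl group on C6, diazo ketone A2, and methoxyacetylene A3.
- Forward key step: irradiation of A2 causes a Wolff rearrangement to a vinylketene. This adds A3 in a [2+2] sense; the cyclobutenone opens on warming to a dienylketene, which closes by 6π electrocyclisation and tautomerises to the phenol A1.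
- For: the 5-OH comes from the ketene carbon and the 7-OMe from A3, so O5 and O7 are differentiated by construction, and the C3 oxygen is carried through as a benzyl ether. On these two points it is stronger than the chosen route, which needs a selective mono-benzylation to make 2 and a late oxidation at C3.
- Against: the key step spends its effort on a ring that 1 already supplies. A2 needs a long synthesis of a fully substituted pyranone acid derivative. The 4-pyranone chromophore absorbs and rearranges under the same light. A3 is volatile and prone to polymerise. Unit 2 must still be built from the dioxolane of A1, and its C3 oxygen remains unsolved.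
- Comparison: the chosen route offers bought A rings, one operation that serves both halves, and a much shorter sequence.

Alternative 2: Both C5–O bonds are cut, leading to the 5,5''-dideoxy tetraacetate A5.
- Forward key step: catalyst A6, which is [RuCl2(p-cymene)]2 with divalent ruthenium, and oxidant A7, which is PhI(OCOCF3)2 with trivalent iodine, are used in a fluorinated carboxylic acid and its anhydride. They should form a five-membered ruthenacycle through each C4 carbonyl and oxygenate C5 of both units, giving the 5,5''-dihydroxy tetraacetate A4 after hydrolysis of the first-formed esters.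
- For: C5 is the only C–H peri to each carbonyl, so the site is unambiguous. The 5-deoxy series allows the alkaline peroxide oxidation of chalcones to install the 3-hydroxyl without aurone formation. On that point it is stronger than the chosen route, and it also avoids an acid-labile 5-O-benzyl group.
- Against: a hot, strongly acidic and oxidising medium meets two electron-rich, triply oxygenated B rings joined by an ether, so arene oxidation and acyloxylation away from the directing group are likely. The acetates can exchange in that medium. Ring A2 with a 7-acetoxy group is deactivated toward metalation. Both sites must react fully or mono-oxygenated material remains. The reaction type is established on simple aryl ketones, not on 3-acyloxychromones.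
- Comparison: both plans add two oxygens twofold at the end, with similar step counts. The chosen one does it at the most nucleophilic positions of the molecule, at 0 °C and under neutral conditions, so its selectivity follows from the substrate and not from a catalyst.

Alternative 3: Ring B1 is cut at C4'–C5' and C1'–C2', which gives the acetonyl ether A9 of the unit 2 flavonol and the vinyl ketone A10 on C2 of the unit 1 chromone.
- Forward key step: the enolate of A9 adds through its aryloxy-bearing carbon to the vinyl group of A10, and the methyl carbon then condenses with the chromonyl ketone to close the cyclohexenone A8, racemic at the aryloxy-bearing carbon.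
- For: two complete flavonoid halves, each with its C3 oxygen in place, are joined late by C–C bond formation. The ether C–O bond comes from a simple phenol alkylation and not from a substitution on a hindered arene. In convergence it is stronger than the chosen route.
- Against: A8 is not aromatic, and the required dehydrogenation competes with loss of the aryloxide from C4', which aromatises the ring while destroying the link between the halves. Enolisation of A9 must occur at the methylene and not at the methyl group. A10 is a doubly activated acceptor next to an electrophilic chromone C2 and a free 5-OH, and is likely to polymerise. Neither A9 nor A10 comes from standard flavonoid chemistry.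
- Comparison: the chosen route forms the ether between two simple benzene derivatives at the start, where failure is cheap, and relies on established reactions up to the key step.

Key step: step 10

## Route

Step 1
Reactants: 1 2',6'-dihydroxy-4'-methoxyacetophenone
Product: 2 2'-benzyloxy-6'-hydroxy-4'-methoxyacetophenone
Conditions: BnBr (1.0 equiv), K2CO3 (1.1 equiv), acetone, reflux
Reagents that add atoms: benzyl bromide, BrCc1ccccc1
Why: Williamson ether synthesis; the two hydroxyls are equivalent, and after the first alkylation the remaining one is locked in a hydrogen bond to the acetyl carbonyl and is much less nucleophilic, so the reaction should stop at the mono-ether with one equivalent of halide.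

Step 2
Reactants: 3 2',4',6'-trihydroxyacetophenone
Product: 4 2',4'-bis(benzyloxy)-6'-hydroxyacetophenone
Conditions: BnBr (2.1 equiv), K2CO3 (2.2 equiv), DMF, rt
Reagents that add atoms: benzyl bromide, BrCc1ccccc1
Why: Williamson ether synthesis; the para hydroxyl reacts first and one ortho hydroxyl second, while the last hydroxyl stays chelated to the carbonyl and is left free for the later pyranone closure.

Step 3
Reactants: 5 4-fluoro-3-hydroxybenzaldehyde
Product: 6 3-(benzyloxy)-4-fluorobenzaldehyde
Conditions: BnBr (1.1 equiv), K2CO3, DMF, rt
Reagents that add atoms: benzyl bromide, BrCc1ccccc1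
Why: Williamson ether synthesis on the only hydroxyl; the aryl fluoride is inert to carbonate at room temperature.

Step 4
Reactants: 6 3-(benzyloxy)-4-fluorobenzaldehyde; 7 methyl 4-hydroxy-3-methoxybenzoate (methyl vanillate)
Product: 8 methyl 4-[2-(benzyloxy)-4-formylphenoxy]-3-methoxybenzoate
Conditions: K2CO3 (2 equiv), DMSO, 120 °C
Reagents that add atoms: none
Why: Nucleophilic aromatic substitution (addition–elimination); the para formyl group stabilises the Meisenheimer intermediate and fluoride is the best leaving group for this mechanism, while 7 offers a single phenoxide, so the ether can form only between C4' and the oxygen para to the ester.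

Step 5
Reactants: 8 methyl 4-[2-(benzyloxy)-4-formylphenoxy]-3-methoxybenzoate
Product: 9 methyl 4-[2-(benzyloxy)-4-(dimethoxymethyl)phenoxy]-3-methoxybenzoate
Conditions: HC(OMe)3, p-TsOH·H2O (cat.), MeOH, rt; Et3N quench
Reagents that add atoms: trimethyl orthoformate, COC(OC)OC
Why: Acid-catalysed acetalisation driven by the orthoformate as water scavenger; methanol as solvent makes ester exchange degenerate, and the acetal is stable to the strong base of the next step.

Step 6
Reactants: 9 methyl 4-[2-(benzyloxy)-4-(dimethoxymethyl)phenoxy]-3-methoxybenzoate; 4 2',4'-bis(benzyloxy)-6'-hydroxyacetophenone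
Product: 10 1-[2,4-bis(benzyloxy)-6-hydroxyphenyl]-3-{4-[2-(benzyloxy)-4-(dimethoxymethyl)phenoxy]-3-methoxyphenyl}propane-1,3-dione
Conditions: LiN(SiMe3)2 (4 equiv), THF, −78 °C to rt; aq. NH4Cl
Reagents that add atoms: none
Why: Crossed Claisen condensation of the phenoxide-enolate dianion of 4 with the non-enolisable ester 9; deprotonation of the 1,3-diketone product by the excess base drives the acylation to completion.

Step 7
Reactants: 10 1-[2,4-bis(benzyloxy)-6-hydroxyphenyl]-3-{4-[2-(benzyloxy)-4-(dimethoxymethyl)phenoxy]-3-methoxyphenyl}propane-1,3-dione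
Product: 11 3-(benzyloxy)-4-{4-[5,7-bis(benzyloxy)-4-oxo-4H-chromen-2-yl]-2-methoxyphenoxy}benzaldehyde
Conditions: p-TsOH·H2O (0.2 equiv), toluene, 80 °C; then 1 M HCl, THF, rt
Reagents that add atoms: water, O
Why: Acid-catalysed cyclodehydration of the 2-hydroxyaryl 1,3-diketone (the phenol adds to the distal carbonyl and the hemiketal loses water to give the aromatic pyranone), as in the last stage of a Baker–Venkataraman flavone synthesis; the same acid hydrolyses the dimethyl acetal, and the mild sulfonic acid is chosen to spare the benzyl ether on O5.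

Step 8
Reactants: 11 3-(benzyloxy)-4-{4-[5,7-bis(benzyloxy)-4-oxo-4H-chromen-2-yl]-2-methoxyphenoxy}benzaldehyde; 2 2'-benzyloxy-6'-hydroxy-4'-methoxyacetophenone
Product: 12 (E)-1-[2-(benzyloxy)-6-hydroxy-4-methoxyphenyl]-3-[3-(benzyloxy)-4-{4-[5,7-bis(benzyloxy)-4-oxo-4H-chromen-2-yl]-2-methoxyphenoxy}phenyl]prop-2-en-1-one
Conditions: KOH (50% aq., excess), EtOH/THF, rt
Reagents that add atoms: none
Why: Claisen–Schmidt condensation; 11 cannot enolise, the aldol loses water by E1cB to the conjugated E-enone (the thermodynamic geometry), and the flavone of unit 2 has no acidic C–H and should survive hydroxide at room temperature.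

Step 9
Reactants: 12 (E)-1-[2-(benzyloxy)-6-hydroxy-4-methoxyphenyl]-3-[3-(benzyloxy)-4-{4-[5,7-bis(benzyloxy)-4-oxo-4H-chromen-2-yl]-2-methoxyphenoxy}phenyl]prop-2-en-1-one
Product: 13 5-(benzyloxy)-2-[3-(benzyloxy)-4-{4-[5,7-bis(benzyloxy)-4-oxo-4H-chromen-2-yl]-2-methoxyphenoxy}phenyl]-7-methoxy-4H-chromen-4-one (tetra-O-benzyl biflavone ether)
Conditions: I2 (0.1 equiv), DMSO, 120 °C
Reagents that add atoms: none
Why: Iodine-catalysed oxidative cyclisation of a 2'-hydroxychalcone; oxa-Michael closure and iodination–elimination give the flavone, and DMSO reoxidises the hydrogen iodide, so only a catalytic amount of halogen meets the benzyl ethers.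

Step 10
Reactants: 13 tetra-O-benzyl biflavone ether
Product: 15 5-(benzyloxy)-2-[3-(benzyloxy)-4-{4-[5,7-bis(benzyloxy)-3-hydroxy-4-oxo-4H-chromen-2-yl]-2-methoxyphenoxy}phenyl]-3-hydroxy-7-methoxy-4H-chromen-4-one (5,3',5'',7''-tetra-O-benzyl target), via bis-epoxide 14 (not isolated)
Conditions: dimethyldioxirane (ca. 0.08 M in acetone, 4 equiv), CH2Cl2, 0 °C to rt, dark; evaporate; then p-TsOH·H2O (cat.), CH2Cl2, rt
Reagents that add atoms: dimethyldioxirane, CC1(C)OO1
Why: Dimethyldioxirane delivers one oxygen atom to each C2=C3 bond in a concerted spiro transition state; this bond is the enol-ether end of a vinylogous ester and the only non-aromatic π bond of 13, so both flavone units should react independently and alike. The closest known reaction type is the dioxirane epoxidation of simple flavones and the acid-induced isomerisation of their epoxides to flavonols, used here twice in one molecule. The two oxiranes of 14 are closed by [2+1] oxygen-atom transfer and are necessarily cis-fused to the pyranone; their four stereocentres arise without control and are all destroyed in the second operation, so nothing stereochemical has to be set and no new ring remains in 15. Catalytic p-TsOH protonates each oxirane oxygen, the C2–O bond ionises to a cation stabilised by O1 and by the para-aryloxy ring B, and loss of H3 gives the enol, which is the 3-hydroxy-4-pyranone held by a hydrogen bond to C4=O. The step needs chemoselectivity for the two pyranone double bonds over the alkoxyarenes and the benzylic C–H bonds; this rests on the faster oxygen transfer to an electron-rich alkene at 0 °C, on the benzyl cap at O5 (no oxidisable phenol and no hydrogen bond draining the enone) and on a limited excess of oxidant. Evaporation removes the remaining oxidant and traces of water before the acid is added, so that elimination and not addition of a nucleophile to the cation ends the sequence.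

Step 11
Reactants: 15 5,3',5'',7''-tetra-O-benzyl target
Product: 16 2-{4-[4-(3,5,7-trihydroxy-4-oxo-4H-chromen-2-yl)-2-methoxyphenoxy]-3-hydroxyphenyl}-3,5-dihydroxy-7-methoxy-4H-chromen-4-one (target, CNP0190193.0)
Conditions: H2 (1 atm), 10% Pd/C, THF/MeOH (1:1), rt
Reagents that add atoms: none
Why: Hydrogenolysis of four aryl benzyl ethers on Pd/C; methyl ethers, the diaryl ether and the tetrasubstituted, electron-poor C2=C3 bonds of the flavonols are not reduced under these conditions.

## Compound list

1 | 2',6'-dihydroxy-4'-methoxyacetophenone | COc1cc(O)c(C(C)=O)c(O)c1 | starting material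
2 | 2'-benzyloxy-6'-hydroxy-4'-methoxyacetophenone | COc1cc(O)c(C(C)=O)c(OCc2ccccc2)c1 | intermediate
3 | 2',4',6'-trihydroxyacetophenone | CC(=O)c1c(O)cc(O)cc1O | starting material
4 | 2',4'-bis(benzyloxy)-6'-hydroxyacetophenone | CC(=O)c1c(O)cc(OCc2ccccc2)cc1OCc1ccccc1 | intermediate
5 | 4-fluoro-3-hydroxybenzaldehyde | O=Cc1ccc(F)c(O)c1 | starting material
6 | 3-(benzyloxy)-4-fluorobenzaldehyde | O=Cc1ccc(F)c(OCc2ccccc2)c1 | intermediate
7 | methyl 4-hydroxy-3-methoxybenzoate (methyl vanillate) | COC(=O)c1ccc(O)c(OC)c1 | starting material
8 | methyl 4-[2-(benzyloxy)-4-formylphenoxy]-3-methoxybenzoate | COC(=O)c1ccc(Oc2ccc(C=O)cc2OCc2ccccc2)c(OC)c1 | intermediate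
9 | methyl 4-[2-(benzyloxy)-4-(dimethoxymethyl)phenoxy]-3-methoxybenzoate | COC(=O)c1ccc(Oc2ccc(C(OC)OC)cc2OCc2ccccc2)c(OC)c1 | intermediate
10 | 1-[2,4-bis(benzyloxy)-6-hydroxyphenyl]-3-{4-[2-(benzyloxy)-4-(dimethoxymethyl)phenoxy]-3-methoxyphenyl}propane-1,3-dione | COC(OC)c1ccc(Oc2ccc(C(=O)CC(=O)c3c(O)cc(OCc4ccccc4)cc3OCc3ccccc3)cc2OC)c(OCc2ccccc2)c1 | intermediate
11 | 3-(benzyloxy)-4-{4-[5,7-bis(benzyloxy)-4-oxo-4H-chromen-2-yl]-2-methoxyphenoxy}benzaldehyde | O=Cc1ccc(Oc2ccc(-c3cc(=O)c4c(OCc5ccccc5)cc(OCc5ccccc5)cc4o3)cc2OC)c(OCc2ccccc2)c1 | intermediate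
12 | (E)-1-[2-(benzyloxy)-6-hydroxy-4-methoxyphenyl]-3-[3-(benzyloxy)-4-{4-[5,7-bis(benzyloxy)-4-oxo-4H-chromen-2-yl]-2-methoxyphenoxy}phenyl]prop-2-en-1-one | COc1cc(O)c(C(=O)/C=C/c2ccc(Oc3ccc(-c4cc(=O)c5c(OCc6ccccc6)cc(OCc6ccccc6)cc5o4)cc3OC)c(OCc3ccccc3)c2)c(OCc2ccccc2)c1 | intermediate
13 | tetra-O-benzyl biflavone ether (both C3 positions unsubstituted) | COc1cc(OCc2ccccc2)c2c(=O)cc(-c3ccc(Oc4ccc(-c5cc(=O)c6c(OCc7ccccc7)cc(OCc7ccccc7)cc6o5)cc4OC)c(OCc4ccccc4)c3)oc2c1 | intermediate
14 | bis(2,3-epoxide) of 13 (each oxirane cis-fused, mixture of stereoisomers, not isolated) | COc1cc(OCc2ccccc2)c2c(c1)OC1(c3ccc(Oc4ccc(C56OC5C(=O)c5c(OCc7ccccc7)cc(OCc7ccccc7)cc5O6)cc4OC)c(OCc4ccccc4)c3)OC1C2=O | intermediate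
15 | 5,3',5'',7''-tetra-O-benzyl target | COc1cc(OCc2ccccc2)c2c(=O)c(O)c(-c3ccc(Oc4ccc(-c5oc6cc(OCc7ccccc7)cc(OCc7ccccc7)c6c(=O)c5O)cc4OC)c(OCc4ccccc4)c3)oc2c1 | intermediate
16 | 2-{4-[4-(3,5,7-trihydroxy-4-oxo-4H-chromen-2-yl)-2-methoxyphenoxy]-3-hydroxyphenyl}-3,5-dihydroxy-7-methoxy-4H-chromen-4-one | COc1cc(O)c2c(=O)c(O)c(-c3ccc(Oc4ccc(-c5oc6cc(O)cc(O)c6c(=O)c5O)cc4OC)c(O)c3)oc2c1 | target

## Step count and uncertain steps

Total step count: 11. Longest linear sequence: 9 steps (steps 3 to 11, from 5); steps 1 and 2 are side branches.

**Step 10 (key step).** The most likely failure is over-oxidation: excess dioxirane can attack the benzylic C–H bonds of the four benzyl ethers or hydroxylate the electron-rich A rings while the second, slower epoxidation is still incomplete. The second risk is capture of the C2 cation by adventitious water, which leads to diols or ring-contracted products in place of the enol. Fallback, setting out from 13 and coming back at 15: C3 metalation in place of electrophilic oxidation. Both C3–H bonds are deprotonated with LiN(iPr)2 in THF at −78 °C and the dianion is trapped with B(OMe)3 to give the 3,3''-bis(dimethoxyboryl) biflavone F1. F1 is oxidised in the same flask with H2O2 and AcOH to 15.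

**Step 6.** The electron-rich ester 9 may be acylated only slowly by the hindered dianion of 4, so that proton transfer and O-acylation compete and conversion stalls. Fallback, from 9 to 10: the ester is saponified with LiOH in aqueous THF to 4-[2-(benzyloxy)-4-(dimethoxymethyl)phenoxy]-3-methoxybenzoic acid F2. F2 is joined to the phenol of 4 with EDC and DMAP to give the aryl ester 2-acetyl-3,5-bis(benzyloxy)phenyl 4-[2-(benzyloxy)-4-(dimethoxymethyl)phenoxy]-3-methoxybenzoate F3. A Baker–Venkataraman acyl shift (KOH, pyridine, 50 °C) then moves the aroyl group from oxygen to carbon and gives 10 by an intramolecular reaction.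

**Step 7.** The benzyl ether on O5, peri to the new carbonyl, is the most acid-labile group and may be lost during cyclodehydration, or the dehydration may stop at the hemiketal if the acid is kept too mild. Fallback, from 9 to 11, avoiding the hot acid closure of a diketone: 9 is reduced with LiAlH4 to {4-[2-(benzyloxy)-4-(dimethoxymethyl)phenoxy]-3-methoxyphenyl}methanol F4 and oxidised with MnO2 to 4-[2-(benzyloxy)-4-(dimethoxymethyl)phenoxy]-3-methoxybenzaldehyde F5. F5 is condensed with 4 (KOH, EtOH) to the chalcone (E)-1-[2,4-bis(benzyloxy)-6-hydroxyphenyl]-3-{4-[2-(benzyloxy)-4-(dimethoxymethyl)phenoxy]-3-methoxyphenyl}prop-2-en-1-one F6. F6 is cyclised with catalytic I2 in DMSO at 120 °C, and brief aqueous HCl in THF completes acetal cleavage to 11.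

**Step 8.** Hydroxide may add to C2 of the existing pyranone of unit 2 and open the ring while the hindered acetophenone 2 condenses slowly. Fallback, from 11 to 13, replacing steps 8 and 9 by acyl-transfer chemistry that needs no hydroxide: 11 is oxidised (NaClO2, NaH2PO4, 2-methyl-2-butene) to 3-(benzyloxy)-4-{4-[5,7-bis(benzyloxy)-4-oxo-4H-chromen-2-yl]-2-methoxyphenoxy}benzoic acid F7. F7 is esterified with the phenol of 2 (EDC, DMAP) to the 2-acetyl-3-(benzyloxy)-5-methoxyphenyl ester F8. F8 is rearranged with the non-nucleophilic base LiN(SiMe3)2 in THF at −20 °C (Baker–Venkataraman acyl shift) to the diketone 1-[2-(benzyloxy)-6-hydroxy-4-methoxyphenyl]-3-[3-(benzyloxy)-4-{4-[5,7-bis(benzyloxy)-4-oxo-4H-chromen-2-yl]-2-methoxyphenoxy}phenyl]propane-1,3-dione F9, which is closed with catalytic p-TsOH in toluene to 13.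

**Step 11.** Partly deprotected intermediates may precipitate and stop the hydrogenolysis, or prolonged exposure may begin to saturate a C2=C3 bond. Fallback, from 15 to 16: Lewis-acid debenzylation with BCl3 and pentamethylbenzene as cation scavenger in CH2Cl2 at −78 °C, which leaves the unchelated methyl ethers. This fallback makes no new compound and is entered as F0.

## Further compounds

F1 | step 10 | 3,3''-bis(dimethoxyboryl) derivative of 13 | COc1cc(OCc2ccccc2)c2c(=O)c(B(OC)OC)c(-c3ccc(Oc4ccc(-c5oc6cc(OCc7ccccc7)cc(OCc7ccccc7)c6c(=O)c5B(OC)OC)cc4OC)c(OCc4ccccc4)c3)oc2c1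
F2 | step 6 | 4-[2-(benzyloxy)-4-(dimethoxymethyl)phenoxy]-3-methoxybenzoic acid | COC(OC)c1ccc(Oc2ccc(C(=O)O)cc2OC)c(OCc2ccccc2)c1
F3 | step 6 | 2-acetyl-3,5-bis(benzyloxy)phenyl 4-[2-(benzyloxy)-4-(dimethoxymethyl)phenoxy]-3-methoxybenzoate | COC(OC)c1ccc(Oc2ccc(C(=O)Oc3cc(OCc4ccccc4)cc(OCc4ccccc4)c3C(C)=O)cc2OC)c(OCc2ccccc2)c1
F4 | step 7 | {4-[2-(benzyloxy)-4-(dimethoxymethyl)phenoxy]-3-methoxyphenyl}methanol | COC(OC)c1ccc(Oc2ccc(CO)cc2OC)c(OCc2ccccc2)c1
F5 | step 7 | 4-[2-(benzyloxy)-4-(dimethoxymethyl)phenoxy]-3-methoxybenzaldehyde | COC(OC)c1ccc(Oc2ccc(C=O)cc2OC)c(OCc2ccccc2)c1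
F6 | step 7 | (E)-1-[2,4-bis(benzyloxy)-6-hydroxyphenyl]-3-{4-[2-(benzyloxy)-4-(dimethoxymethyl)phenoxy]-3-methoxyphenyl}prop-2-en-1-one | COC(OC)c1ccc(Oc2ccc(/C=C/C(=O)c3c(O)cc(OCc4ccccc4)cc3OCc3ccccc3)cc2OC)c(OCc2ccccc2)c1
F7 | step 8 | 3-(benzyloxy)-4-{4-[5,7-bis(benzyloxy)-4-oxo-4H-chromen-2-yl]-2-methoxyphenoxy}benzoic acid | O=C(O)c1ccc(Oc2ccc(-c3cc(=O)c4c(OCc5ccccc5)cc(OCc5ccccc5)cc4o3)cc2OC)c(OCc2ccccc2)c1
F8 | step 8 | 2-acetyl-3-(benzyloxy)-5-methoxyphenyl 3-(benzyloxy)-4-{4-[5,7-bis(benzyloxy)-4-oxo-4H-chromen-2-yl]-2-methoxyphenoxy}benzoate | COc1cc(OC(=O)c2ccc(Oc3ccc(-c4cc(=O)c5c(OCc6ccccc6)cc(OCc6ccccc6)cc5o4)cc3OC)c(OCc3ccccc3)c2)c(C(C)=O)c(OCc2ccccc2)c1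
F9 | step 8 | 1-[2-(benzyloxy)-6-hydroxy-4-methoxyphenyl]-3-[3-(benzyloxy)-4-{4-[5,7-bis(benzyloxy)-4-oxo-4H-chromen-2-yl]-2-methoxyphenoxy}phenyl]propane-1,3-dione | COc1cc(O)c(C(=O)CC(=O)c2ccc(Oc3ccc(-c4cc(=O)c5c(OCc6ccccc6)cc(OCc6ccccc6)cc5o4)cc3OC)c(OCc3ccccc3)c2)c(OCc2ccccc2)c1
F0 | step 11 | none | none
A1 | alternative 1 | 3-(benzyloxy)-2-{3-(benzyloxy)-4-[4-(1,3-dioxolan-2-yl)-2-methoxyphenoxy]phenyl}-5-hydroxy-7-methoxy-4H-chromen-4-one | COc1cc(O)c2c(=O)c(OCc3ccccc3)c(-c3ccc(Oc4ccc(C5OCCO5)cc4OC)c(OCc4ccccc4)c3)oc2c1
A2 | alternative 1 | 3-(benzyloxy)-2-{3-(benzyloxy)-4-[4-(1,3-dioxolan-2-yl)-2-methoxyphenoxy]phenyl}-6-(2-diazoacetyl)-4H-pyran-4-one | [N-]=[N+]=CC(=O)c1cc(=O)c(OCc2ccccc2)c(-c2ccc(Oc3ccc(C4OCCO4)cc3OC)c(OCc3ccccc3)c2)o1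
A3 | alternative 1 | methoxyacetylene | COC#C
A4 | alternative 2 | 3,3',3'',7''-tetraacetate of the target | COc1cc(O)c2c(=O)c(OC(C)=O)c(-c3ccc(Oc4ccc(-c5oc6cc(OC(C)=O)cc(O)c6c(=O)c5OC(C)=O)cc4OC)c(OC(C)=O)c3)oc2c1
A5 | alternative 2 | 5,5''-dideoxy-3,3',3'',7''-tetraacetate | COc1ccc2c(=O)c(OC(C)=O)c(-c3ccc(Oc4ccc(-c5oc6cc(OC(C)=O)ccc6c(=O)c5OC(C)=O)cc4OC)c(OC(C)=O)c3)oc2c1
A6 | alternative 2 | [RuCl2(p-cymene)]2 | Cc1ccc(C(C)C)cc1.Cc1ccc(C(C)C)cc1.Cl[Ru]Cl.Cl[Ru]Cl
A7 | alternative 2 | PhI(OCOCF3)2 | O=C(OI(OC(=O)C(F)(F)F)c1ccccc1)C(F)(F)F
A8 | alternative 3 | 6-aryloxy-3-(chromon-2-yl)cyclohex-2-enone joining both halves (racemic) | O=C1C=C(c2oc3cc(OC)cc(O)c3c(=O)c2OCc2ccccc2)CCC1Oc1ccc(-c2oc3cc(OCc4ccccc4)cc(OCc4ccccc4)c3c(=O)c2OCc2ccccc2)cc1OC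
A9 | alternative 3 | 3,5,7-tris(benzyloxy)-2-[3-methoxy-4-(2-oxopropoxy)phenyl]-4H-chromen-4-one | CC(=O)COc1ccc(-c2oc3cc(OCc4ccccc4)cc(OCc4ccccc4)c3c(=O)c2OCc2ccccc2)cc1OC
A10 | alternative 3 | 2-acryloyl-3-(benzyloxy)-5-hydroxy-7-methoxy-4H-chromen-4-one | C=CC(=O)c1oc2cc(OC)cc(O)c2c(=O)c1OCc1ccccc1
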